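**Retrosynthetic overview**
1. Target ⇒ allyl removal and auxiliary reduction ⇒ anti-glycolate aldol between O-allylvanillin 8 and the aryloxyacetyl imide made on the ring B phenol of 14 (sets C7 and C8).
2. 14 ⇒ acyclic triol ⇒ trans aldol adduct of (R)-β-(arylmethyl)-γ-butyrolactone 11 with 8; the tetrahydrofuran is closed by benzylic SN1 etherification (sets C7').
3. 11 ⇒ enantioselective ring-expansion carbonylation (four- to five-membered ring) of the prochiral 3-(arylmethyl)oxetane 10 (sets C8, which then controls C8' and C7').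
4. 10 ⇒ aryl bromide 4 + 3-(bromomethyl)oxetane; all three arenes ⇒ catechol (MeI; NBS/PivCl for ring B; glyoxylic acid, then allyl bromide, for rings A and C).
5. Ring order: oxetane (bought) → γ-lactone (ring expansion) → tetrahydrofuran (lactone reduced, ring re-closed onto C7').

Assumption: the SMILES is read as the (7R,8S)-erythro-guaiacylglycerol 8-O-4 ether (tetrahydrofuran 2S,3R,4R: 2,3-trans, 3,4-cis); ring A = glycerol aryl, ring B = benzyl aryl, ring C = tetrahydrofuran aryl.

**Route**

Step 1
Reactants: 1 catechol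
Product: 2 guaiacol (2-methoxyphenol)
Conditions: MeI (1.0 equiv), K2CO3, acetone, reflux
Reagents that add atoms: iodomethane, CI
Why: Williamson mono-O-methylation with one equivalent of MeI; unreacted catechol and the dimethyl ether are removed by base extraction and distillation.

Step 2
Reactants: 2 guaiacol
Product: 4 4-bromo-2-methoxyphenyl pivalate, via 4-bromo-2-methoxyphenol 3 (not isolated)
Conditions: NBS, MeCN, 0 °C; then Et3N, PivCl, DMAP (cat.), 0 °C → rt
Reagents that add atoms: N-bromosuccinimide, O=C1CCC(=O)N1Br; pivaloyl chloride, CC(C)(C)C(Cl)=O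
Why: Electrophilic aromatic bromination goes para to the free OH (the strongest director), and the phenol is then O-acylated in the same pot so that ring B carries an ester that a later hydride step removes.

Step 3
Reactants: 2 guaiacol; 5 glyoxylic acid
Product: 7 vanillin, via 4-hydroxy-3-methoxymandelic acid 6 (not isolated)
Conditions: NaOH, H2O, 30 °C; then CuSO4 (cat.), O2, 95 °C; then H2SO4 to pH 3
Reagents that add atoms: none
Why: Phenoxide hydroxyalkylation para to the OH by glyoxylate followed by copper-catalysed aerobic oxidative decarboxylation, the established technical vanillin process.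

Step 4
Reactants: 7 vanillin
Product: 8 4-(allyloxy)-3-methoxybenzaldehyde
Conditions: allyl bromide, K2CO3, DMF, rt
Reagents that add atoms: allyl bromide, C=CCBr
Why: Williamson etherification gives a phenol protecting group that survives enolates, hydrides and mild acid and is later removed without hydrogenolysis.

Step 5
Reactants: 4 4-bromo-2-methoxyphenyl pivalate; 9 3-(bromomethyl)oxetane
Product: 10 2-methoxy-4-(oxetan-3-ylmethyl)phenyl pivalate
Conditions: NiI2 (10 mol%), 4,4'-di-tert-butyl-2,2'-bipyridine (10 mol%), NaI (25 mol%), Zn (2 equiv), DMPU, 60 °C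
Reagents that add atoms: none
Why: Nickel-catalysed reductive cross-electrophile coupling of an aryl bromide with a primary alkyl bromide, run under neutral reducing conditions that tolerate the aryl ester and the oxetane.

Step 6
Reactants: 10 2-methoxy-4-(oxetan-3-ylmethyl)phenyl pivalate
Product: 11 2-methoxy-4-{[(3R)-5-oxooxolan-3-yl]methyl}phenyl pivalate
Conditions: [(salen)Cr(THF)2][Co(CO)4] (5 mol%; salen = (R,R)-N,N'-bis(3,5-di-tert-butylsalicylidene)cyclohexane-1,2-diaminate, trivalent chromium), CO (60 bar), DME, 50 °C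
Reagents that add atoms: carbon monoxide, [C-]#[O+]
Why: Proposed new method: an enantioselective, desymmetrising ring-expansion carbonylation of a 3-substituted oxetane, in which the chromium-salen cation binds the oxetane oxygen, [Co(CO)4]− opens the ring by backside attack at the pro-S CH2 (the enantio-determining event inside the chiral salen pocket), the alkylcobalt inserts CO by 1,2-migration of the alkyl group onto carbon monoxide and the chromium alkoxide closes onto the acylcobalt to give the five-membered lactone with the (R) centre; the closest known reaction type is the non-enantioselective Lewis acid/tetracarbonylcobaltate ring-expansion carbonylation of epoxides and oxetanes, together with chiral-Lewis-acid desymmetrisation of 3-substituted oxetanes by other nucleophiles.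

Step 7
Reactants: 11 (R)-lactone; 8 4-(allyloxy)-3-methoxybenzaldehyde
Product: 12 (3S,4R)-3-[(4-allyloxy-3-methoxyphenyl)(hydroxy)methyl]-4-(3-methoxy-4-pivaloyloxybenzyl)dihydrofuran-2(3H)-one (both carbinol epimers)
Conditions: LDA (1.05 equiv), THF, −78 °C; then 8; AcOH quench at −78 °C
Reagents that add atoms: none
Why: Lithium enolate aldol addition in which the aldehyde approaches anti to the C4 arylmethyl group, giving the 3,4-trans lactone (C8' set); the carbinol centre is re-set in step 8, so its epimer ratio does not matter.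

Step 8
Reactants: 12 trans aldol lactone
Product: 14 4'-O-allyl-protected tetrahydrofuran, via triol 13 (not isolated)
Conditions: LiAlH4, THF, 0 °C → rt; then 1 M aq. HCl to pH 1, 0 °C → rt, 30 min
Reagents that add atoms: none
Why: Hydride reduction opens the lactone and cleaves the pivalate, and acid then closes the ring by SN1 cycloetherification through the p-alkoxybenzyl cation, the primary C9 hydroxyl adding trans to the neighbouring CH2OH (2,3-trans, C7' = S) while the untouched C8/C8' centres become 3,4-cis on the new ring; the acid treatment is kept short to avoid Friedel–Crafts closure onto ring B.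

Step 9
Reactants: 15 chloroacetyl chloride
Product: 16 (S)-4-benzyl-3-(chloroacetyl)oxazolidin-2-one
Conditions: (S)-4-benzyloxazolidin-2-one, n-BuLi, THF, −78 °C; then 15
Reagents that add atoms: (S)-4-benzyloxazolidin-2-one, O=C1N[C@@H](Cc2ccccc2)CO1
Why: N-acylation of the lithiated Evans auxiliary by the acid chloride.

Step 10
Reactants: 14 4'-O-allyl-protected tetrahydrofuran; 16 (S)-4-benzyl-3-(chloroacetyl)oxazolidin-2-one
Product: 17 ring B O-{2-[(S)-4-benzyl-2-oxooxazolidin-3-yl]-2-oxoethyl} ether of 14
Conditions: K2CO3, NaI (cat.), acetone, 40 °C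
Reagents that add atoms: none
Why: SN2 O-alkylation (Williamson, iodide-assisted) of the only phenoxide present by the activated α-chloro imide; the primary alcohol is not deprotonated by carbonate and stays free.

Step 11
Reactants: 17 aryloxyacetyl imide; 8 4-(allyloxy)-3-methoxybenzaldehyde
Product: 19 anti-aldol imide (2R,3R), via bis(trimethylsilyl) ether 18 (not isolated)
Conditions: MgCl2 (20 mol%), NaSbF6 (30 mol%), Et3N, TMSCl (3 equiv), EtOAc, 23 °C; then 1 M aq. HCl/THF (1:5), 0 °C
Reagents that add atoms: chlorotrimethylsilane, C[Si](C)(C)Cl (silicon stays only in 18)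
Why: Evans magnesium-halide-catalysed direct anti-aldol, in which the (S)-benzyl group of the magnesium-chelated enolate blocks one face (C8, S in the final diol) and the boat-type transition state places the new C7–O anti to the aryloxy group (7R, erythro), while TMSCl traps the aldolate and masks the free primary hydroxyl in situ.

Step 12
Reactants: 19 anti-aldol imide
Product: 20 (1R,2S)-1-(4-allyloxy-3-methoxyphenyl)-2-(ring B aryloxy)propane-1,3-diol (bis-allyl ether of the target)
Conditions: LiBH4, THF, MeOH (2 equiv), 0 °C; aq. NH4Cl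
Reagents that add atoms: none
Why: Reductive cleavage of the N-acyloxazolidinone by LiBH4 gives the primary alcohol C9 without touching C7 or C8 and releases the auxiliary.

Step 13
Reactants: 20 bis-allyl ether
Product: 21 target, CNP0158473.3
Conditions: Pd(PPh3)4 (5 mol%), morpholine (10 equiv), THF, rt
Reagents that add atoms: none
Why: Tsuji–Trost deallylation, in which zerovalent palladium ionises both aryl allyl ethers and morpholine traps the π-allyl units, conditions that leave the benzylic alcohol and the benzylic tetrahydrofuran C–O bond untouched.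

**Compound list**
1 | catechol (benzene-1,2-diol) | Oc1ccccc1O | starting material
2 | guaiacol (2-methoxyphenol) | COc1ccccc1O | intermediate
3 | 4-bromo-2-methoxyphenol | COc1cc(Br)ccc1O | intermediate (not isolated)
4 | 4-bromo-2-methoxyphenyl pivalate | COc1cc(Br)ccc1OC(=O)C(C)(C)C | intermediate
5 | glyoxylic acid | O=CC(=O)O | starting material
6 | 4-hydroxy-3-methoxymandelic acid (racemic) | COc1cc(C(O)C(=O)O)ccc1O | intermediate (not isolated)
7 | vanillin | COc1cc(C=O)ccc1O | intermediate
8 | 4-(allyloxy)-3-methoxybenzaldehyde | COc1cc(C=O)ccc1OCC=C | intermediate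
9 | 3-(bromomethyl)oxetane | BrCC1COC1 | starting material
10 | 2-methoxy-4-(oxetan-3-ylmethyl)phenyl pivalate | COc1cc(CC2COC2)ccc1OC(=O)C(C)(C)C | intermediate
11 | 2-methoxy-4-{[(3R)-5-oxooxolan-3-yl]methyl}phenyl pivalate, the (R)-β-arylmethyl-γ-butyrolactone | O=C1C[C@@H](Cc2ccc(OC(=O)C(C)(C)C)c(OC)c2)CO1 | intermediate
12 | (3S,4R)-3-[(4-allyloxy-3-methoxyphenyl)(hydroxy)methyl]-4-(3-methoxy-4-pivaloyloxybenzyl)dihydrofuran-2(3H)-one, carbinol carbon as both epimers | O=C1OC[C@H](Cc2ccc(OC(=O)C(C)(C)C)c(OC)c2)[C@H]1C(O)c1ccc(OCC=C)c(OC)c1 | intermediate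
13 | (2R,3R)-2-[(4-allyloxy-3-methoxyphenyl)(hydroxy)methyl]-3-(4-hydroxy-3-methoxybenzyl)butane-1,4-diol, carbinol carbon as both epimers | OC[C@H](Cc1ccc(O)c(OC)c1)[C@H](CO)C(O)c1ccc(OCC=C)c(OC)c1 | intermediate (not isolated)
14 | [(2S,3R,4R)-2-(4-allyloxy-3-methoxyphenyl)-4-(4-hydroxy-3-methoxybenzyl)tetrahydrofuran-3-yl]methanol | COc1cc(C[C@H]2CO[C@H](c3ccc(OCC=C)c(OC)c3)[C@H]2CO)ccc1O | intermediate
15 | chloroacetyl chloride | ClCC(Cl)=O | starting material
16 | (S)-4-benzyl-3-(chloroacetyl)oxazolidin-2-one | O=C(CCl)N1[C@@H](Cc2ccccc2)COC1=O | intermediate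
17 | (S)-4-benzyl-3-(aryloxyacetyl)oxazolidin-2-one, aryloxy = ring B oxygen of 14 | COc1cc(C[C@H]2CO[C@H](c3ccc(OCC=C)c(OC)c3)[C@H]2CO)ccc1OCC(=O)N1[C@@H](Cc2ccccc2)COC1=O | intermediate
18 | bis(trimethylsilyl) ether of 19 (C7–OTMS and C9'–OTMS) | COc1cc([C@@H](O[Si](C)(C)C)[C@H](C(=O)N2[C@@H](Cc3ccccc3)COC2=O)Oc2ccc(C[C@H]3CO[C@H](c4ccc(OCC=C)c(OC)c4)[C@H]3CO[Si](C)(C)C)cc2OC)ccc1OCC=C | intermediate (not isolated)
19 | (S)-4-benzyl-3-[(2R,3R)-3-(4-allyloxy-3-methoxyphenyl)-3-hydroxy-2-(ring B aryloxy)propanoyl]oxazolidin-2-one | COc1cc([C@@H](O)[C@H](C(=O)N2[C@@H](Cc3ccccc3)COC2=O)Oc2ccc(C[C@H]3CO[C@H](c4ccc(OCC=C)c(OC)c4)[C@H]3CO)cc2OC)ccc1OCC=C | intermediate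
20 | (1R,2S)-1-(4-allyloxy-3-methoxyphenyl)-2-[4-{[(2S,3R,4R)-2-(4-allyloxy-3-methoxyphenyl)-3-(hydroxymethyl)tetrahydrofuran-4-yl]methyl}-2-methoxyphenoxy]propane-1,3-diol | COc1cc([C@@H](O)[C@H](CO)Oc2ccc(C[C@H]3CO[C@H](c4ccc(OCC=C)c(OC)c4)[C@H]3CO)cc2OC)ccc1OCC=C | intermediate
21 | (1R,2S)-1-(4-hydroxy-3-methoxyphenyl)-2-[4-{[(2S,3R,4R)-2-(4-hydroxy-3-methoxyphenyl)-3-(hydroxymethyl)tetrahydrofuran-4-yl]methyl}-2-methoxyphenoxy]propane-1,3-diol | COc1cc([C@@H](O)[C@H](CO)Oc2ccc(C[C@H]3CO[C@H](c4ccc(O)c(OC)c4)[C@H]3CO)cc2OC)ccc1O | target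

**Step count and risks**

Total steps: 13. Longest linear sequence: 10 (steps 1, 2, 5, 6, 7, 8, 10, 11, 12, 13).

Three steps most likely to fail:

Step 6 (the proposed carbonylation). The risks are low enantioselectivity, cationic oligomerisation of the oxetane and slow turnover under CO pressure. The sense of induction is not predictable and must be checked on 11 by chiral HPLC; the (S,S)-ligand is used instead if the (R,R)-ligand gives the antipode. Fallback with known chemistry, from 4 back to 11: 4 is coupled under the nickel/zinc conditions of step 5 with 3-(bromomethyl)cyclobutan-1-one F1 to give 2-methoxy-4-[(3-oxocyclobutyl)methyl]phenyl pivalate F2. Its known catalytic asymmetric Baeyer–Villiger desymmetrisation (Sc(OTf)3 with a chiral N,N'-dioxide ligand, mCPBA, EtOAc, −20 °C) then gives lactone 11.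

Step 11 (magnesium-catalysed anti-aldol). The α-aryloxy group can compete for magnesium and erode the anti selectivity or the facial sense, and the electron-rich aldehyde is a slow acceptor. The erythro assignment is checked by the H7/H8 coupling and against the threo isomer. Fallback, from 14 back to 20: 14 is O-alkylated (K2CO3, acetone) with S-ethyl bromothioacetate F3 to give S-ethyl aryloxythioacetate F4. TMSOTf/Et3N converts F4 into the (Z)-ketene silyl thioacetal F5, silylating the primary hydroxyl as well. The established anti-selective Mukaiyama aldol of α-alkoxy thioester silyl ketene acetals with aromatic aldehydes (Sn(OTf)2, chiral 1-methyl-2-(piperidin-1-ylmethyl)pyrrolidine, Bu2Sn(OAc)2, CH2Cl2, −78 °C; aqueous acid work-up), run with 8 and the diamine enantiomer that the published correlation assigns to the (2R,3R) adduct, gives thioester F6. LiBH4 reduces F6 to diol 20.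

Step 5 (reductive cross-coupling). The risks are biaryl formation, hydrodebromination of 4, and opening of the oxetane by zinc halide or iodide at 60 °C. Fallback, from 4 back to 10: 3-methyleneoxetane F7 is hydroborated with 9-BBN (THF, rt) to B-(oxetan-3-ylmethyl)-9-borabicyclo[3.3.1]nonane F8, which is coupled with 4 in a B-alkyl Suzuki–Miyaura reaction (Pd(dppf)Cl2, K3PO4, THF/H2O, 60 °C) to give 10.

**Further compounds**
F1 | step 6 | 3-(bromomethyl)cyclobutan-1-one | O=C1CC(CBr)C1
F2 | step 6 | 2-methoxy-4-[(3-oxocyclobutyl)methyl]phenyl pivalate | COc1cc(CC2CC(=O)C2)ccc1OC(=O)C(C)(C)C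
F3 | step 11 | S-ethyl bromothioacetate | BrCC(=O)SCC
F4 | step 11 | S-ethyl 2-(ring B aryloxy)ethanethioate derived from 14 | COc1cc(C[C@H]2CO[C@H](c3ccc(OCC=C)c(OC)c3)[C@H]2CO)ccc1OCC(=O)SCC
F5 | step 11 | (Z)-ketene silyl thioacetal of F4 with the primary hydroxyl as trimethylsilyl ether | COc1cc(C[C@H]2CO[C@H](c3ccc(OCC=C)c(OC)c3)[C@H]2CO[Si](C)(C)C)ccc1O/C=C(/O[Si](C)(C)C)SCC
F6 | step 11 | S-ethyl (2R,3R)-3-(4-allyloxy-3-methoxyphenyl)-3-hydroxy-2-(ring B aryloxy)propanethioate | COc1cc([C@@H](O)[C@H](C(=O)SCC)Oc2ccc(C[C@H]3CO[C@H](c4ccc(OCC=C)c(OC)c4)[C@H]3CO)cc2OC)ccc1OCC=C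
F7 | step 5 | 3-methyleneoxetane | C=C1COC1
F8 | step 5 | B-(oxetan-3-ylmethyl)-9-borabicyclo[3.3.1]nonane | C1CC2CCCC(C1)B2CC1COC1
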